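**Retrosynthetic overview**

1. The target is (−)-epigallocatechin-(4β→6)-(−)-epigallocatechin 3-O-gallate: upper unit 2R,3R,4S (2,3-cis, 3,4-trans), lower unit 2R,3R, galloyl ester on the lower 3-O, interflavan bond from upper C4 to lower C6.
2. The only skeletal disconnection is the C4–C6 interflavan bond, made as the plant is presumed to make it: an electrophilic epigallocatechin extension unit (C4 cation at the leucodelphinidin oxidation level) is captured by ring A of the free-phenolic starter unit EGCG.
3. The cation is not taken from an isolated 4-activated flavan: DDQ abstracts the C4 hydride of benzyl-masked epigallocatechin, and unprotected EGCG is coupled in the same flask (a formal C4–H/C6–H dehydrogenative coupling). The 2,3-cis unit forces 4β attack.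
4. Ring order: no ring is closed in the flask. Rings A, C and B of both flavan units (with C2 and C3 already set) and the galloyl ring arrive complete in the two tea catechins, where the biosynthesis has already formed them.
5. The last operation is hydrogenolysis of the five benzyl ethers.

Assumption: (−)-epigallocatechin and (−)-epigallocatechin 3-O-gallate, both isolated in bulk from green tea, count as cheap commercial starting materials of natural 2R,3R configuration.

**Step 1**
Reactants: 1 (−)-epigallocatechin; 2 benzyl bromide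
Product: 3 5,7,3',4',5'-penta-O-benzyl-(−)-epigallocatechin
Conditions: BnBr (5.5 equiv), K2CO3 (6 equiv), DMF, −10 °C → rt, Ar
Reagents that add atoms: benzyl bromide, BrCc1ccccc1
Why: Williamson O-benzylation, in which K2CO3 ionises only the five phenols (the secondary 3-OH stays free) and neither stereocentre (C2, C3) takes part, so 3 keeps the 2R,3R configuration of 1.

**Step 2**
Reactants: 3 5,7,3',4',5'-penta-O-benzyl-(−)-epigallocatechin; 4 2-ethoxyethanol; 5 (−)-epigallocatechin 3-O-gallate (EGCG)
Product: 7 5,7,3',4',5'-penta-O-benzyl-epigallocatechin-(4β→6)-epigallocatechin 3-O-gallate, via 4β-(2-ethoxyethoxy) ether 6 (not isolated)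
Conditions: DDQ (1.2 equiv), 4 (5 equiv), CH2Cl2, rt, 2 h; then 5 (5 equiv), TsOH·H2O (0.3 equiv), THF, 0 °C → rt; RP-18 separation of the C6-linked isomer from the C8-linked isomer
Reagents that add atoms: none
Why: Proposed new method: DDQ removes hydride from C4 of 3 (benzylic, pushed by the 5- and 7-benzyloxy groups and O1) and 4 holds the cation as the 4β-ether 6, a stand-in for the leucodelphinidin-type extension unit; TsOH then re-ionises 6 (SN1) and the free phloroglucinol-type ring A of 5 captures the cation by Friedel–Crafts alkylation at C6 (C8 competes) from the β face, anti to the α-disposed 3-OH and 2-aryl group, which sets C4 as 4S (3,4-trans) as in every 2,3-cis proanthocyanidin; the closest known reactions are the DDQ C4-alkoxylation of benzylated flavan-3-ols followed by Lewis-acid coupling and the acid-catalysed condensation of flavan-3,4-diols with free-phenolic flavan-3-ols, here merged in one flask.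

**Step 3**
Reactants: 7 5,7,3',4',5'-penta-O-benzyl-epigallocatechin-(4β→6)-epigallocatechin 3-O-gallate
Product: 8 (−)-epigallocatechin-(4β→6)-(−)-epigallocatechin 3-O-gallate (target)
Conditions: H2 (1 atm), Pd(OH)2/C, THF/MeOH/H2O, rt
Reagents that add atoms: none
Why: Catalytic hydrogenolysis (O-debenzylation) is neutral, so the galloyl ester, the interflavan C–C bond and the five existing stereocentres are untouched and no new stereocentre arises.

**Compound list**

1 | (−)-epigallocatechin, (2R,3R)-2-(3,4,5-trihydroxyphenyl)chromane-3,5,7-triol | O[C@@H]1Cc2c(O)cc(O)cc2O[C@@H]1c1cc(O)c(O)c(O)c1 | starting material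
2 | benzyl bromide | BrCc1ccccc1 | starting material
3 | 5,7,3',4',5'-penta-O-benzyl-(−)-epigallocatechin, (2R,3R)-5,7-bis(benzyloxy)-2-[3,4,5-tris(benzyloxy)phenyl]chroman-3-ol, 3-OH free | O[C@@H]1Cc2c(OCc3ccccc3)cc(OCc3ccccc3)cc2O[C@@H]1c1cc(OCc2ccccc2)c(OCc2ccccc2)c(OCc2ccccc2)c1 | intermediate
4 | 2-ethoxyethanol | CCOCCO | starting material
5 | (−)-epigallocatechin 3-O-gallate (EGCG), (2R,3R)-5,7-dihydroxy-2-(3,4,5-trihydroxyphenyl)chroman-3-yl 3,4,5-trihydroxybenzoate | O=C(O[C@@H]1Cc2c(O)cc(O)cc2O[C@@H]1c1cc(O)c(O)c(O)c1)c1cc(O)c(O)c(O)c1 | starting material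
6 | (2R,3R,4S)-5,7-bis(benzyloxy)-4-(2-ethoxyethoxy)-2-[3,4,5-tris(benzyloxy)phenyl]chroman-3-ol (4β-ether, 2,3-cis, 3,4-trans) | CCOCCO[C@H]1c2c(OCc3ccccc3)cc(OCc3ccccc3)cc2O[C@H](c2cc(OCc3ccccc3)c(OCc3ccccc3)c(OCc3ccccc3)c2)[C@@H]1O | intermediate
7 | 5,7,3',4',5'-penta-O-benzyl-epigallocatechin-(4β→6)-epigallocatechin 3-O-gallate (benzyl groups on the upper unit only; upper unit 2R,3R,4S; lower unit 2R,3R) | O=C(O[C@@H]1Cc2c(cc(O)c([C@H]3c4c(OCc5ccccc5)cc(OCc5ccccc5)cc4O[C@H](c4cc(OCc5ccccc5)c(OCc5ccccc5)c(OCc5ccccc5)c4)[C@@H]3O)c2O)O[C@@H]1c1cc(O)c(O)c(O)c1)c1cc(O)c(O)c(O)c1 | intermediate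
8 | (−)-epigallocatechin-(4β→6)-(−)-epigallocatechin 3-O-gallate (upper unit 2R,3R,4S; lower unit 2R,3R; gallate on the lower 3-O) | O=C(O[C@@H]1Cc2c(cc(O)c([C@H]3c4c(O)cc(O)cc4O[C@H](c4cc(O)c(O)c(O)c4)[C@@H]3O)c2O)O[C@@H]1c1cc(O)c(O)c(O)c1)c1cc(O)c(O)c(O)c1 | target

**Step count and risks**

Total step count: 3. Longest linear sequence: 3 (1 → 3 → 7 → 8).

The step most likely to fail is step 2. Residual DDQ can oxidise part of 5, the cation may be captured poorly in the mixed medium, and C8 of 5 is intrinsically about three times as reactive as C6, so 7 is expected as the minor regioisomer. The fallback sets out from 3 and comes back at 7. It gives up the one-flask kinetic coupling: 6 is isolated after the DDQ stage and condensed with 5 in a second flask (TMSOTf cat., CH2Cl2/THF, −20 °C). The dominant C8-linked regioisomer 5,7,3',4',5'-penta-O-benzyl-epigallocatechin-(4β→8)-epigallocatechin 3-O-gallate F1 is separated and converted into 7 by acid-catalysed interflavan exchange (HCl 0.1 M in dioxane/THF, excess 5, 40 °C). Ipso-protonation at C8 releases the same C4 cation together with 5 (retro-Friedel–Crafts, the reaction that underlies thiolysis and phloroglucinolysis of proanthocyanidins), and the cation re-partitions between C8 and C6. To my recollection the 4→6 bond is the less acid-labile of the two, so repeated passes should drain F1 into 7.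

Second is step 1. Pyrogallol phenolates are air-sensitive, and C-benzylation at C6/C8 or incomplete alkylation can cut the yield. The fallback sets out from 5 and comes back at 3. The cheaper 5 is perbenzylated with 2 (K2CO3, DMF) to octa-O-benzyl-(−)-epigallocatechin 3-O-gallate F2, and the tri-O-benzylgalloyl group is then removed by transesterification (NaOMe, MeOH/THF, rt). With all phenols capped, C2 cannot epimerise, and 3 is obtained beside methyl 3,4,5-tris(benzyloxy)benzoate.

Third is step 3. Debenzylation of a substrate with thirteen free phenols can stall, or the product can be over-reduced or air-oxidised on the catalyst. The fallback sets out from 7 and comes back at 8 (no new compound, F0). It replaces reductive cleavage by Lewis-acid dealkylation: BCl3 (excess), pentamethylbenzene as benzyl-cation scavenger, CH2Cl2, −78 °C, then MeOH. This removes the aryl benzyl ethers by an SN1-type path without H2 or Pd and should leave the ester and the interflavan C–C bond intact at that temperature.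

**Further compounds**

F1 | step 2 | 5,7,3',4',5'-penta-O-benzyl-epigallocatechin-(4β→8)-epigallocatechin 3-O-gallate (C8-linked regioisomer of 7) | O=C(O[C@@H]1Cc2c(O)cc(O)c([C@H]3c4c(OCc5ccccc5)cc(OCc5ccccc5)cc4O[C@H](c4cc(OCc5ccccc5)c(OCc5ccccc5)c(OCc5ccccc5)c4)[C@@H]3O)c2O[C@@H]1c1cc(O)c(O)c(O)c1)c1cc(O)c(O)c(O)c1
F2 | step 1 | octa-O-benzyl-(−)-epigallocatechin 3-O-gallate | O=C(O[C@@H]1Cc2c(OCc3ccccc3)cc(OCc3ccccc3)cc2O[C@@H]1c1cc(OCc2ccccc2)c(OCc2ccccc2)c(OCc2ccccc2)c1)c1cc(OCc2ccccc2)c(OCc2ccccc2)c(OCc2ccccc2)c1
F0 | step 3 | none | none
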